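**Retrosynthetic overview**

1. The central CH2 is cut by a retro-Knoevenagel/Michael disconnection: the target is two molecules of isobutyrylfilicinic acid joined by formaldehyde.
2. The six-membered acylfilicinic acid ring is cut at its acyl-bearing carbon: a one-carbon ring expansion (1,2-acyl shift with loss of N2) of 3,3-dimethylcyclopentane-1,2,4-trione by 1-diazo-3-methylbutan-2-one brings in that ring carbon and the isobutyryl group together.
3. The five-membered trione comes from 3-methylbutan-2-one and dimethyl oxalate (Claisen, then Dieckmann); the diazo ketone comes from isobutyryl chloride and (trimethylsilyl)diazomethane.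
4. Ring order: five-membered carbocycle first, then its expansion to the six-membered ring, then coupling of two six-membered rings through CH2.

Assumption: the target SMILES has no stereocentre and no stereogenic double bond, so the compound is achiral and no stereocontrol is needed. Enolised tricarbonyl rings are drawn in the tautomer of the given SMILES.

Locants used for the trione 4: C1 and C2 are the vicinal dione, C3 is CMe2, C4 is the enolised carbonyl, C5 is the ring CH.

**Route**

Step 1
Reactants: 1 3-methylbutan-2-one; 2 dimethyl oxalate
Product: 4 3,3-dimethylcyclopentane-1,2,4-trione (enol form 4-hydroxy-5,5-dimethylcyclopent-3-ene-1,2-dione), via methyl 5-methyl-2,4-dioxohexanoate 3 (not isolated)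
Conditions: KOtBu (2.5 equiv), THF, 0 °C → 65 °C, 8 h; then 2 M aq HCl
Reagents that add atoms: none
Why: A crossed Claisen condensation of the methyl-side enolate of 1 with the non-enolisable diester 2 gives 3, and a Dieckmann-type closure of the isopropyl methine onto the remaining ester builds the five-membered ring with its quaternary CMe2, driven by formation of the stabilised vinylogous-acid enolate of 4; no stereocentre is formed.

Step 2
Reactants: 5 isobutyryl chloride (2-methylpropanoyl chloride); 6 (trimethylsilyl)diazomethane
Product: 7 1-diazo-3-methylbutan-2-one
Conditions: 6 (2.0 equiv, 2 M in hexanes), THF/MeCN 1:1, 0 °C → rt, 20 h; volatiles evaporated, short SiO2 plug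
Reagents that add atoms: none
Why: Arndt–Eistert-type C-acylation of the nucleophilic diazo carbon by the acid chloride, followed by chloride-induced loss of the silyl group as Me3SiCl, gives the acceptor diazo ketone; no stereocentre is formed.

Step 3
Reactants: 4 3,3-dimethylcyclopentane-1,2,4-trione; 7 1-diazo-3-methylbutan-2-one
Product: 9 isobutyrylfilicinic acid [3,5-dihydroxy-4,4-dimethyl-2-(2-methylpropanoyl)cyclohexa-2,5-dien-1-one], via β-oxido diazonium adduct 8 (not isolated)
Conditions: Sc(OTf)3 (20 mol%), 4 Å MS, CH2Cl2, −20 °C → rt, 7 (1.3 equiv) added over 2 h; then 1 M aq HCl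
Reagents that add atoms: none
Why: Proposed new method: trivalent scandium chelates the vicinal C1/C2 dione of 4, in which C4 is tied up as the enol so that C1 is only a vinylogous-acid carbonyl and the C2 ketone is the one electrophilic site; the diazo carbon of 7 adds to C2 to give 8, and the sp2 acyl carbon C1, not the crowded quaternary C3, undergoes the 1,2-shift with loss of N2, which inserts CH(COiPr) between C1 and C2 and expands the five-membered ring to the six-membered β-triketone, which enolises at once to the acidic 9 and so resists a second insertion; the closest known reactions are the Lewis-acid-catalysed Tiffeneau–Demjanov-type homologation of ketones, isatins and α-keto esters with α-diazo carbonyl compounds and the classical diazomethane ring expansion of cyclic 1,2-diones, but insertion of an acceptor diazo ketone into the C(O)–C(O) bond of a cyclopentane-1,2,4-trione to build an acylfilicinic acid ring has not been shown.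

Step 4
Reactants: 9 isobutyrylfilicinic acid (2 equiv); 10 formaldehyde
Product: 12 2,2'-methylenebis[3,5-dihydroxy-4,4-dimethyl-6-(2-methylpropanoyl)cyclohexa-2,5-dien-1-one] (the target), via methylidene trione 11 (not isolated)
Conditions: 10 as 37% aq CH2O (0.5 equiv), 1% aq KOH, 0 °C → rt, 15 min; then 1 M aq HCl
Reagents that add atoms: none
Why: Base-mediated Knoevenagel condensation of the only free nucleophilic ring carbon (C6) of one molecule of 9 with formaldehyde gives the enone 11, and Michael addition of a second enolate of 9 gives the methylene-bridged dimer, the established way to albaspidin-type methylenebis(acylfilicinic acids); the bridge carbon is not a stereocentre.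

**Compound list**

1 | 3-methylbutan-2-one | CC(C)C(C)=O | starting material
2 | dimethyl oxalate | COC(=O)C(=O)OC | starting material
3 | methyl 5-methyl-2,4-dioxohexanoate | COC(=O)C(=O)CC(=O)C(C)C | intermediate (not isolated)
4 | 3,3-dimethylcyclopentane-1,2,4-trione, drawn as its enol 4-hydroxy-5,5-dimethylcyclopent-3-ene-1,2-dione | OC1=CC(=O)C(=O)C1(C)C | intermediate
5 | isobutyryl chloride (2-methylpropanoyl chloride) | CC(C)C(Cl)=O | starting material
6 | (trimethylsilyl)diazomethane | C[Si](C)(C)C=[N+]=[N-] | starting material
7 | 1-diazo-3-methylbutan-2-one | CC(C)C(=O)C=[N+]=[N-] | intermediate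
8 | 1-(1-diazonio-3-methyl-2-oxobutyl)-4-hydroxy-5,5-dimethyl-2-oxocyclopent-3-en-1-olate (zwitterion, scandium-bound in the flask; its two transient stereocentres form unselectively and are lost in the shift) | CC(C)C(=O)C([N+]#N)C1([O-])C(=O)C=C(O)C1(C)C | intermediate (not isolated)
9 | isobutyrylfilicinic acid, 3,5-dihydroxy-4,4-dimethyl-2-(2-methylpropanoyl)cyclohexa-2,5-dien-1-one | CC(C)C(=O)C1=C(O)C(C)(C)C(O)=CC1=O | intermediate
10 | formaldehyde | C=O | starting material
11 | 5-hydroxy-6,6-dimethyl-2-methylidene-4-(2-methylpropanoyl)cyclohex-4-ene-1,3-dione | CC(C)C(=O)C1=C(O)C(C)(C)C(=O)C(=C)C1=O | intermediate (not isolated)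
12 | 2,2'-methylenebis[3,5-dihydroxy-4,4-dimethyl-6-(2-methylpropanoyl)cyclohexa-2,5-dien-1-one] (achiral) | CC(C)C(=O)C1=C(O)C(C)(C)C(O)=C(CC2=C(O)C(C)(C)C(O)=C(C(=O)C(C)C)C2=O)C1=O | target

**Count**

Total steps: 4. Longest linear sequence: 3 (steps 1, 3, 4, or steps 2, 3, 4).

**Steps most likely to fail, with fallbacks**

Step 3 (the proposed new ring expansion). Possible failures are O-alkylation of the acidic enol of 4 by the activated diazo ketone, epoxide formation from 8 instead of the shift, migration of C3 instead of C1, and catalyst sequestration by the chelating product. The fallback uses known chemistry, sets out from 4 and comes back at 9. Compound 4 is treated with excess ethereal diazomethane in Et2O/MeOH at 0 °C → rt. This methylates the enol, effects the classical uncatalysed diazomethane homologation of the cyclic 1,2-dione with acyl shift, and methylates the new β-diketone, giving 3,5-dimethoxy-4,4-dimethylcyclohexa-2,5-dien-1-one F1 together with its 2,4-dienone isomer. Hydrolysis of both enol ethers with 2 M aq HCl at reflux gives filicinic acid (3,5-dihydroxy-4,4-dimethylcyclohexa-2,5-dien-1-one) F2. Friedel–Crafts C-acylation of F2 with 5 (1.0 equiv, AlCl3, nitrobenzene, rt) then gives 9. The acyl group is thus introduced after, not during, the ring expansion, at the cost of two more steps.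

Step 1 (one-pot Claisen/Dieckmann through a tertiary carbanion). The ring closure that forms the quaternary carbon may stall at 3, or 3 may revert by retro-Claisen cleavage. The fallback sets out from 1 and comes back at 4, and forms the quaternary carbon first. Compound 1 is converted under thermodynamic control (Me3SiCl, NaI, Et3N, MeCN) into trimethyl[(3-methylbut-2-en-2-yl)oxy]silane F3. Mukaiyama-type C-acylation of F3 with methyl chlorooxoacetate (ZnCl2, CH2Cl2, −78 °C → 0 °C) gives methyl 3,3-dimethyl-2,4-dioxopentanoate F4. The unhindered methyl ketone enolate of F4 (LiN(SiMe3)2, THF, −78 °C → 0 °C) then closes onto the ester in a Dieckmann reaction to give 4.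

Step 2 (diazo ketone from an α-branched, ketene-prone acid chloride; volatile product). The fallback sets out from 1 and comes back at 7, using detrifluoroacetylative diazo transfer. The kinetic methyl enolate of 1 (LiN(SiMe3)2, THF, −78 °C) is acylated with 2,2,2-trifluoroethyl trifluoroacetate to give 1,1,1-trifluoro-5-methylhexane-2,4-dione F5. Treatment of F5 with methanesulfonyl azide, Et3N and water in MeCN at rt transfers the diazo group and cleaves the trifluoroacetyl group, giving 7.

**Further compounds**

F1 | step 3 | 3,5-dimethoxy-4,4-dimethylcyclohexa-2,5-dien-1-one | COC1=CC(=O)C=C(OC)C1(C)C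
F2 | step 3 | filicinic acid, 3,5-dihydroxy-4,4-dimethylcyclohexa-2,5-dien-1-one | OC1=CC(=O)C=C(O)C1(C)C
F3 | step 1 | trimethyl[(3-methylbut-2-en-2-yl)oxy]silane | CC(C)=C(C)O[Si](C)(C)C
F4 | step 1 | methyl 3,3-dimethyl-2,4-dioxopentanoate | COC(=O)C(=O)C(C)(C)C(C)=O
F5 | step 2 | 1,1,1-trifluoro-5-methylhexane-2,4-dione | CC(C)C(=O)CC(=O)C(F)(F)F
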